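The numbers of this flask belong to no real substance; the run is a simulation.

Time is what this run of 80 min has to spare, and the thing to watch is how much of it the solid substrate takes to go into solution.

    starting material ⇌ reactive form (K1 = 2.0, k1 = 0.012 s⁻¹)
    coupling partner + reactive form ⇌ product (K2 = 30 M⁻¹, k2 = 32 M⁻¹ s⁻¹)
    solid substrate ⇌ starting material, rate k3*(cs3 - [starting material]) while solid is left; crystals form when [starting material] > cs3 (cs3 = 0.85 M, k3 = 0.0073 s⁻¹)

solid substrate 1.5 M; coupling partner 1.42 M; time 80 min

* part of the solid substrate that has turned into other species by 80 min (what has only dissolved does not count)
* product at 80 min, in percent of the solid substrate charged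

- given per volume of solution although it is solid: solid substrate
- at the start none of the solid substrate is in solution
- what has only dissolved of solid substrate counts as not reacted
- run time (flask): 80 min

My own reckoning uses rates alone. With no starting material yet in solution, the solid substrate first dissolves at k3·cs3 = 0.372 M min⁻¹. Dissolved starting material then slows this until step 1 carries off what arrives, which leaves the dissolving at a factor k1/(k1+k3) of its first rate:

slowing by dissolved starting material = 0.622

At the start the return of reactive form through step 1 costs little, because at the charged amount of coupling partner the forward rate of step 2 takes it up in 0.0220 s, far faster than its return time of 167 s, and that factor, reckoned for the start, is: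

slowing by return of reactive form = 1.00

Dividing the charge by the slowed rate gives the clearing time, the time the solid substrate needs to enter solution at the slowed rate:

clearing time = 1.5 M / (0.372 M min⁻¹ × 0.622 × 1.00) = 6.48 min

The run is 12.3 clearing times long, so the solid substrate should be in solution well before the end. This reckoning gives a time and stops there, with no percentage.

The forecast gives 93.6 % for conv and 80.7 % for y_P, and its ground opens: “The solid should be gone within about ten minutes”.

The simulation gives 93.6 % and 80.7 %, agreeing with the forecast.

In this flask the solid substrate stands at 0 % at 8.00 min, later than the clearing time, and product goes from 79.3 % then to 80.7 % at 40.0 min. The neighbouring flask, charged with 2.5 M of solid substrate, reckons at the same slowed rate to a clearing time of 10.8 min, an estimate made at the charged amount of coupling partner, and its run is 7.41 such times long. At 80.0 min that flask holds 0 % solid substrate, with conv 84.8 % and y_P 54.4 %, and its coupling partner, the limiting reagent at 0.568 equiv, stands at 4.2 % of its charge.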